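If two products grow side by side from one substrate, each by its own one-way step and both steps of the same order, the rate of one divided by the rate of the other holds neither time nor concentration. So I read that ratio from the larch run before reckoning on the flask.

| flask | substrate | remark | time |
|---|---|---|---|
| larch | 0.28 M | run made earlier |  |
| flask | 0.14 M |  | 15 d |

larch run (percent of the substrate charged)

| time / d | target / % | isomer of the product / % |
|---|---|---|
| 0.417 | 4 | 19 |
| 1.04 | 8 | 43 |
| 2.08 | 14 | 62 |
| 3.00 | 15 | 66 |

(each reading ± 1.5 percentage points)



- share of target in target plus isomer of the product at 40 min
- share of target in target plus isomer of the product at 15 h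
- share of target in target plus isomer of the product at 15 d
- which of target and isomer of the product there is more of at 15 d

I went through the larch run in slow motion. At 0.417 d, the first reading, target made up 17.4% of the two products, and 77.0% of the charge was read as neither. At 2.08 d the share was 18.4%, and at 3.00 d it was 18.5%, with 19.0% unread. That remainder ended smaller than it began, yet the share stayed flat within the scatter, so I took the two steps to have one order.

Summed target over summed isomer of the product gave 0.216. I call this S, the target made per isomer of the product made, a selectivity factor. The share is then S/(1+S), or 17.7%, and the flask's charge, half that of the larch run, cancels.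

For the flask, 15 h lies among the readings. But 40 min is 15.0 times earlier than the first reading, and 15 d is 5.00 times later than the last, so both ends were extrapolations. I still committed to 17.7%, with the isomer of the product ahead since S is less than one.

The forecast, reckoned by its maker, stood close to mine: 18%, 18% and 18%, with isomer of the product ahead, on the ground that “both channels appear to have the same order”.

The flask gave 53.2% at 40 min, 17.5% at 15 h and 24.9% at 15 d, with isomer of the product ahead, 73.2% against 24.2% of target.

    substrate ⇌ other conformer (K = 4.50, k = 2.00 h⁻¹)
    substrate → target (k = 0.0250 h⁻¹)
    other conformer → isomer of the product (k = 0.0310 h⁻¹)
    target ⇌ isomer of the product (K = 2.00, k = 0.00160 h⁻¹)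
    substrate + target → side product (k = 0.120 L mol⁻¹ h⁻¹)
    substrate ⇌ dormant form (K = 1.70, k = 0.0160 h⁻¹)

The share reckoned from S of 0.216 met the flask at the middle time and lay below it at both ends; in the flask, target and isomer of the product stood level at 0.0317 d. The neighbouring flask was charged with 0.56 M of substrate, 4.00 times the flask's charge. S holds no charge, so the same reckoning gave that neighbouring flask 17.7% as well. At the early, middle and latest times that neighbouring flask gave 53.0%, 16.7% and 23.9%.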